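The west run and the south-east run differ in precatalyst by a factor of 4.00 and in nothing else.

| setting | west | south-east | flask |
|---|---|---|---|
| substrate | 0.10 M | 0.10 M | 0.10 M |
| partner | 0.20 M | 0.20 M | 0.200 M |
| precatalyst | 0.065 mM | 0.26 mM | 0.13 mM |
| remark | run made earlier | run made earlier |  |

- west (time / s: product / %, substrate / %): 10.0: 4.4, 97.0; 12.0: 5.8, 94.5; 15.0: 6.5, 93.7; 25.0: 11.5, 86.8; 40.0: 22.6, 79.9; 60.0: 30.0, 68.6; 90.0: 45.5, 54.3
- south-east (time / s: product / %, substrate / %): 12.0: 17.2, 79.2; 25.0: 44.8, 54.2; 40.0: 68.6, 29.9; 50.0: 83.5, 16.9; 60.0: 90.8, 8.2; 80.0: 99.4, 1.3; 90.0: 101.1, 0

(readings scatter by 1 percentage point)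

- the numbers in the tables scatter with a standard deviation of 1 percentage point
- what may be going on: precatalyst <-> free catalyst; partner + free catalyst -> catalyst intermediate A; catalyst intermediate C -> free catalyst + product; substrate + catalyst intermediate A -> catalyst intermediate B; catalyst intermediate B -> released group + catalyst intermediate C
- no earlier run changes the charge of partner; that part of a forecast is a guess

- factor on the rate of making product when 30% of the substrate are converted if partner is charged twice over
- factor on the rate when 30% of the substrate are converted if precatalyst is charged at 0.025 mM instead

Both runs reach the same substrate level, 54.3% and 54.2%, at 90.0 s and 25.0 s. If every charged catalyst kept one pace, charge times time would agree. It gives 5.85 mM·s and 6.50 mM·s, a gap of 11.1%, against a scatter of 1 percentage point on 45.7% converted.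

The gap need not mean a slower pace. Suppose a short constant lag while precatalyst opens. Equal charge times time after the lag requires a lag of 3.33 s, as a reading. That lag takes a larger part of the south-east time than of the west time. Then τ = 0.123 s is the turn time, the seconds one charged catalyst spends per product after the lag.

Two readings set two constants, so this proves nothing yet. At 12.0 s, the south-east run should stand at 18.3% converted. Its readings give 17.2% as product and 20.8% as substrate lost, on either side of that.

For the flask, 30% conversion should come at 31.8 s. At fixed conversion the rate is charge over τ, so the lower charge gives a factor of 0.192. The lag stays small there, against 151 s to reach that conversion. But τ may hold a part that depends on c_partner, and no run separates it.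

The forecast gives 1.08 (1 to 1.3) for partner: “Turnover is therefore limited after partner and substrate entry”. For precatalyst it gives 0.215 (0.18 to 0.26), above the reckoning here.

The simulation gives 1.41 and 0.192. The flask reaches 30% at 31.1 s, against 31.8 s from τ, and the factor for the lower charge equals the charge ratio, 0.192.

    precatalyst ⇌ free catalyst (K = 0.560, k = 0.240 /s)
    partner + free catalyst → catalyst intermediate A (k = 230 /M/s)
    catalyst intermediate C → free catalyst + product (k = 57.0 /s)
    substrate + catalyst intermediate A → catalyst intermediate B (k = 650 /M/s)
    catalyst intermediate B → released group + catalyst intermediate C (k = 47.0 /s)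

By these constants, the flask's turn time at 30% conversion holds 0.0712 s that scales with 1/c_partner, the entry of partner with precatalyst in balance with free catalyst, which is more than the 0.0608 s for the other steps. With partner charged twice over, the first part falls to 0.0327 s, and the sum falls by a factor of 1.41.

All runs were computed for substances that don't exist.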